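(Readings and results are simulated for substances that don't exist; the scatter is artificial.)

The time of reading, 120 min, lies later than the last reading of either earlier run, 80.0 min, so the readings had to be carried forward.

| setting | theta | alpha | Wednesday's | Thursday's |
|---|---|---|---|---|
| starting material | 0.20 M | 0.20 M | 0.20 M | 0.20 M |
| partner A | 0.22 M | 0.22 M | 0.220 M | 0.220 M |
| partner B | 0.18 M | 0.61 M | 0.300 M | 0.900 M |
| remark | run made earlier | run made earlier |  |  |
| time |  |  | 2.0 h | 2.0 h |

| run | time / min | homo product / % | target / % | starting material / % | isomer of the product / % |
|---|---|---|---|---|---|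
| theta | 6.00 | 0 | 0.4 | 96.4 | 0 |
| theta | 10.0 | 0.7 | 0 | 94.1 | 0 |
| theta | 15.0 | 0.3 | 0.2 | 92.3 | 0 |
| theta | 25.0 | 1.3 | 2.1 | 90.0 | 0.9 |
| theta | 40.0 | 3.3 | 4.3 | 85.1 | 1.1 |
| theta | 60.0 | 5.4 | 7.7 | 81.6 | 2.6 |
| theta | 80.0 | 6.0 | 7.8 | 79.2 | 3.6 |
| alpha | 6.00 | 0.7 | 1.2 | 88.8 | 0.4 |
| alpha | 10.0 | 3.1 | 2.2 | 84.0 | 0 |
| alpha | 15.0 | 5.7 | 5.4 | 76.8 | 0.3 |
| alpha | 25.0 | 9.9 | 11.2 | 66.8 | 1.4 |
| alpha | 40.0 | 13.0 | 18.1 | 55.7 | 4.1 |
| alpha | 60.0 | 15.6 | 23.9 | 44.9 | 9.5 |
| alpha | 80.0 | 17.9 | 27.7 | 36.4 | 14.4 |

(scatter of a reading: 0.5 percentage points)

- percentages count the starting material that a species holds: one homo product counts as two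
- what was read earlier has a scatter of 0.5 percentage points, one standard deviation

* which of these there is most of at the end, counted by the starting material in it, Wednesday's (starting material / isomer of the product / homo product / target)
* which of these there is most of at the end, counted by the starting material in it, Thursday's (starting material / isomer of the product / homo product / target)
* amount of the one of these that there is most of at the end, in percent of the starting material charged, Wednesday's
* amount of the one of these that there is most of at the end, in percent of the starting material charged, Thursday's

Which of target and isomer of the product led on Thursday's turned on a fork: a molecule that has become target may pass into isomer of the product, so I followed it and asked for its chances. I call isomer of the product over target, both as fractions of the charge, the isomer odds. In the alpha run they read 0.227, 0.397 and 0.520 at 40.0 min, 60.0 min and 80.0 min. The theta run, with 0.18 M of partner B against 0.61 M, read 0.462 at that same last time, where the alpha run read 0.520; with so little target in the theta run, that gap was of the size the scatter gives, so I took a change of partner B to move the odds little and carried the alpha odds over to Thursday's. But the rises were shrinking: the second read 0.716 of the first, a reading with the scatter on it, much as in a relaxation with one time constant. I assumed that factor held for two more equal steps, and the isomer odds at 120 min came to 0.670. That is below one, so I expected target ahead of isomer of the product on Thursday's.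

For Wednesday's the forecast said starting material at 56 %, and I had nothing against that. For Thursday's it said isomer of the product at 40 %, with target at 28 %: “so isomer leads, though not by a wide margin”. There my reckoning differed from it.

Wednesday's ended with starting material at 59.4 %, and Thursday's with target at 36.4 %. Isomer of the product stood at 25.0 % on Thursday's, so the odds there were 0.687, against my 0.670.

    starting material + partner B → open intermediate (k = 5.60 × 10⁻⁴ M⁻¹ s⁻¹)
    partner B + partner A → second intermediate (k = 0.00140 M⁻¹ s⁻¹)
    open intermediate + second intermediate → target (k = 0.0100 M⁻¹ s⁻¹)
    2 open intermediate → homo product (k = 0.0130 M⁻¹ s⁻¹)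
    target ⇌ isomer of the product (K = 0.840, k = 3.10 × 10⁻⁴ s⁻¹)

The neighbouring flask was Thursday's with 0.055 M of partner A, and I held the same 0.670 against it. That neighbouring flask gave target 12.6 % and isomer of the product 8.76 %, odds of 0.695, while the homo product held the most, 66.4 %.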